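The route rests on leaving out the two innermost phenolic oxygens until the macrocycle exists. The precursor is the 17-membered dideoxy macrocycle carrying one MOM ether on ring A and one on ring C; it is assembled by two Wittig couplings, an SNAr etherification and an Ullmann ring closure. In one operation, twofold directed ortho-lithiation, borylation and peroxide oxidation then converts ring A C4–H and ring C C3–H (each ring numbered from its CH2-bearing carbon) into C–OH. The step exploits that each of these CH carbons sits between a MOM-oxy carbon and a diaryl-ether carbon, so two oxygens direct the base to the same site. Acid then removes both MOM groups.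

Key step: step 11

Remark on the chemistry: both Wittig olefinations should give E/Z mixtures that are carried on unseparated, because step 9 saturates both double bonds. Compounds 5, 7–10, 13 and 14 are therefore written without alkene geometry. The target has no stereocentre.

Labels: ring A is the ring from 3,5-dihydroxybenzaldehyde (C1 bridge carbon, C3 OMOM, C5 O–ring B). Ring B is the para-phenylene. Ring C is the ring from 2,4-dihydroxybenzaldehyde (C1 bridge carbon, C2 O–ring D, C4 OMOM). Ring D is the ortho-phenylene.

Step 1
Reactants: 1 2,4-dihydroxybenzaldehyde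
Product: 2 2-hydroxy-4-(methoxymethoxy)benzaldehyde
Conditions: MOMCl (1.1 equiv), K2CO3, acetone, 0 °C → rt
Reagents that add atoms: chloromethyl methyl ether, COCCl
Why: Williamson-type MOM ether formation in which the C2 hydroxyl, held in a hydrogen bond to the formyl group, reacts far more slowly than the exposed C4 hydroxyl, so mono-protection at C4 is expected.

Step 2
Reactants: 2 2-hydroxy-4-(methoxymethoxy)benzaldehyde; 3 (4-bromobenzyl)triphenylphosphonium bromide
Product: 5 2-[2-(4-bromophenyl)ethenyl]-5-(methoxymethoxy)phenol (E/Z mixture), via 4-bromobenzylidene(triphenyl)phosphorane 4 (not isolated)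
Conditions: 3 (1.2 equiv), KOtBu (2.4 equiv), THF, 0 °C; then 2, 0 → 50 °C; aq NH4Cl
Reagents that add atoms: none
Why: Wittig olefination of a semi-stabilized benzylic ylide in which the extra base holds the ortho-hydroxyl as its phenoxide, which slows but should not prevent carbonyl addition, and the alkene geometry is irrelevant because the double bond is saturated in step 9.

Step 3
Reactants: 5 2-[2-(4-bromophenyl)ethenyl]-5-(methoxymethoxy)phenol; 6 2-fluorobenzaldehyde
Product: 7 2-{2-[2-(4-bromophenyl)ethenyl]-5-(methoxymethoxy)phenoxy}benzaldehyde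
Conditions: K2CO3, DMA, 130 °C
Reagents that add atoms: none
Why: Nucleophilic aromatic substitution by addition–elimination, in which the ortho-formyl group stabilizes the Meisenheimer adduct and fluoride leaves, while the unactivated aryl bromide and the MOM ether are inert to carbonate.

Step 4
Reactants: 7 2-{2-[2-(4-bromophenyl)ethenyl]-5-(methoxymethoxy)phenoxy}benzaldehyde
Product: 8 (2-{2-[2-(4-bromophenyl)ethenyl]-5-(methoxymethoxy)phenoxy}phenyl)methanol
Conditions: NaBH4, MeOH/THF, 0 °C
Reagents that add atoms: none
Why: Borohydride reduction of the aldehyde to the benzylic alcohol, which leaves the aryl bromide, the alkene and the acetal untouched.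

Step 5
Reactants: 8 (2-{2-[2-(4-bromophenyl)ethenyl]-5-(methoxymethoxy)phenoxy}phenyl)methanol
Product: 9 1-[2-(4-bromophenyl)ethenyl]-2-[2-(bromomethyl)phenoxy]-4-(methoxymethoxy)benzene
Conditions: CBr4, PPh3, CH2Cl2, 0 °C → rt
Reagents that add atoms: carbon tetrabromide, BrC(Br)(Br)Br
Why: Appel bromination, chosen because it runs under neutral conditions and releases no free HBr that could cleave the MOM ether.

Step 6
Reactants: 9 1-[2-(4-bromophenyl)ethenyl]-2-[2-(bromomethyl)phenoxy]-4-(methoxymethoxy)benzene
Product: 10 (2-{2-[2-(4-bromophenyl)ethenyl]-5-(methoxymethoxy)phenoxy}benzyl)triphenylphosphonium bromide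
Conditions: PPh3, toluene, 100 °C
Reagents that add atoms: triphenylphosphine, c1ccc(cc1)P(c1ccccc1)c1ccccc1
Why: SN2 quaternization of the phosphine by the benzylic bromide, the aryl bromide being unreactive toward PPh3 without a transition metal.

Step 7
Reactants: 11 3,5-dihydroxybenzaldehyde
Product: 12 3-hydroxy-5-(methoxymethoxy)benzaldehyde
Conditions: MOMCl (1.0 equiv), K2CO3 (1.0 equiv), acetone, 0 °C → rt; chromatography
Reagents that add atoms: chloromethyl methyl ether, COCCl
Why: Statistical Williamson-type mono-etherification of a symmetric diphenol with one equivalent of electrophile, the mono-ether being separable from recovered 11 and the bis-ether.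

Step 8
Reactants: 10 (2-{2-[2-(4-bromophenyl)ethenyl]-5-(methoxymethoxy)phenoxy}benzyl)triphenylphosphonium bromide; 12 3-hydroxy-5-(methoxymethoxy)benzaldehyde
Product: 14 3-[2-(2-{2-[2-(4-bromophenyl)ethenyl]-5-(methoxymethoxy)phenoxy}phenyl)ethenyl]-5-(methoxymethoxy)phenol (mixture of alkene isomers), via ring D benzylidene(triphenyl)phosphorane 13 (not isolated)
Conditions: 10, KOtBu (1.1 equiv), THF, 0 °C; then 12 pre-treated with KOtBu (1.1 equiv), 0 °C → rt; aq NH4Cl
Reagents that add atoms: none
Why: Wittig olefination in which the phenol of 12 is carried as its phenoxide, which sits meta to the formyl group and therefore cannot deactivate it by resonance.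

Step 9
Reactants: 14 3-[2-(2-{2-[2-(4-bromophenyl)ethenyl]-5-(methoxymethoxy)phenoxy}phenyl)ethenyl]-5-(methoxymethoxy)phenol
Product: 15 3-[2-(2-{2-[2-(4-bromophenyl)ethyl]-5-(methoxymethoxy)phenoxy}phenyl)ethyl]-5-(methoxymethoxy)phenol
Conditions: p-TsNHNH2 (excess), NaOAc, DME/H2O, reflux
Reagents that add atoms: none
Why: Diimide reduction, a metal-free concerted syn transfer of two hydrogens from HN=NH generated in the flask, should saturate both stilbene double bonds without any risk of hydrogenolysis of the aryl bromide.

Step 10
Reactants: 15 3-[2-(2-{2-[2-(4-bromophenyl)ethyl]-5-(methoxymethoxy)phenoxy}phenyl)ethyl]-5-(methoxymethoxy)phenol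
Product: 16 dideoxy macrocycle bis(methoxymethyl) ether
Conditions: CuI (30 mol %), N,N-dimethylglycine hydrochloride, Cs2CO3, 1,4-dioxane, 100 °C, slow addition of 15 to about 2 mM final concentration
Reagents that add atoms: none
Why: Intramolecular Ullmann diaryl ether synthesis catalysed by monovalent copper with an amino acid ligand, in which the only phenoxide (ring A C5–O) is arylated by the only aryl halide (ring B) and high dilution favours closure of the 17-membered ring over oligomerization.

Step 11
Reactants: 16 dideoxy macrocycle bis(methoxymethyl) ether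
Product: 19 bis(methoxymethyl) ether of the target, via dilithio macrocycle 17 (not isolated), via bis(dimethoxyboryl) macrocycle 18 (not isolated)
Conditions: n-BuLi (3 equiv), TMEDA (3 equiv), THF, −20 → 0 °C; B(OMe)3 (6 equiv), −78 °C → rt; 30% aq H2O2, aq NaOH, 0 °C → rt; Na2S2O3, NH4Cl work-up
Reagents that add atoms: hydrogen peroxide, OO
Why: TMEDA-activated n-BuLi coordinates to the MOM acetal oxygens and removes ring A C4–H and ring C C3–H, the only protons flanked by two oxygen-bearing carbons (OMOM on one side, diaryl ether oxygen on the other), to give dilithio species 17; B(OMe)3 captures both carbanions as aryl boronates 18, and hydroperoxide anion then adds to boron and triggers 1,2-migration of the aryl group from boron to oxygen, hydrolysis releasing the two phenols. The closest known reaction type is directed ortho-metalation of resorcinol-type bis-ethers at the carbon between the two oxygens followed by borylation and oxidation, here run at two sites of one molecule. No ring is closed and no stereocentre is formed. The selectivity needed is metalation only at the two doubly flanked positions and not at the singly activated positions of rings A to D or at the benzylic CH2 groups; the cooperative coordination and the inductive acidification by two ortho oxygens, together with a limited excess of base and low temperature, should secure it. Adding the borate at −78 °C and oxidizing in the same flask with alkaline peroxide should limit protodeboronation of the hindered boronates.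

Step 12
Reactants: 19 bis(methoxymethyl) ether of the target
Product: 20 target macrocycle (CNP0114693.0)
Conditions: 3 M aq HCl, MeOH, 45 °C, argon
Reagents that add atoms: none
Why: Acid-catalysed acetal cleavage of the two aryl MOM ethers, to which the diaryl ethers and the CH2CH2 bridges are inert, with an inert atmosphere to protect the two catechol units from air oxidation.

Compound list
1 | 2,4-dihydroxybenzaldehyde | O=Cc1ccc(O)cc1O | starting material
2 | 2-hydroxy-4-(methoxymethoxy)benzaldehyde | O=Cc1ccc(OCOC)cc1O | intermediate
3 | (4-bromobenzyl)triphenylphosphonium bromide | [Br-].Brc1ccc(C[P+](c2ccccc2)(c2ccccc2)c2ccccc2)cc1 | starting material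
4 | 4-bromobenzylidene(triphenyl)phosphorane | Brc1ccc(C=P(c2ccccc2)(c2ccccc2)c2ccccc2)cc1 | intermediate (not isolated)
5 | 2-[2-(4-bromophenyl)ethenyl]-5-(methoxymethoxy)phenol, E/Z mixture | COCOc1ccc(C=Cc2ccc(Br)cc2)c(O)c1 | intermediate
6 | 2-fluorobenzaldehyde | O=Cc1ccccc1F | starting material
7 | 2-{2-[2-(4-bromophenyl)ethenyl]-5-(methoxymethoxy)phenoxy}benzaldehyde, E/Z mixture | COCOc1ccc(C=Cc2ccc(Br)cc2)c(Oc2ccccc2C=O)c1 | intermediate
8 | (2-{2-[2-(4-bromophenyl)ethenyl]-5-(methoxymethoxy)phenoxy}phenyl)methanol, E/Z mixture | COCOc1ccc(C=Cc2ccc(Br)cc2)c(Oc2ccccc2CO)c1 | intermediate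
9 | 1-[2-(4-bromophenyl)ethenyl]-2-[2-(bromomethyl)phenoxy]-4-(methoxymethoxy)benzene, E/Z mixture | COCOc1ccc(C=Cc2ccc(Br)cc2)c(Oc2ccccc2CBr)c1 | intermediate
10 | (2-{2-[2-(4-bromophenyl)ethenyl]-5-(methoxymethoxy)phenoxy}benzyl)triphenylphosphonium bromide, E/Z mixture | [Br-].COCOc1ccc(C=Cc2ccc(Br)cc2)c(Oc2ccccc2C[P+](c2ccccc2)(c2ccccc2)c2ccccc2)c1 | intermediate
11 | 3,5-dihydroxybenzaldehyde | O=Cc1cc(O)cc(O)c1 | starting material
12 | 3-hydroxy-5-(methoxymethoxy)benzaldehyde | O=Cc1cc(O)cc(OCOC)c1 | intermediate
13 | ylide of 10, (2-{2-[2-(4-bromophenyl)ethenyl]-5-(methoxymethoxy)phenoxy}benzylidene)triphenylphosphorane | COCOc1ccc(C=Cc2ccc(Br)cc2)c(Oc2ccccc2C=P(c2ccccc2)(c2ccccc2)c2ccccc2)c1 | intermediate (not isolated)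
14 | 3-[2-(2-{2-[2-(4-bromophenyl)ethenyl]-5-(methoxymethoxy)phenoxy}phenyl)ethenyl]-5-(methoxymethoxy)phenol, mixture of alkene isomers | COCOc1ccc(C=Cc2ccc(Br)cc2)c(Oc2ccccc2C=Cc2cc(O)cc(OCOC)c2)c1 | intermediate
15 | 3-[2-(2-{2-[2-(4-bromophenyl)ethyl]-5-(methoxymethoxy)phenoxy}phenyl)ethyl]-5-(methoxymethoxy)phenol | COCOc1ccc(CCc2ccc(Br)cc2)c(Oc2ccccc2CCc2cc(O)cc(OCOC)c2)c1 | intermediate
16 | dideoxy macrocycle bis(methoxymethyl) ether: 17-membered ring, ring A with C3 OMOM and C5 O–ring B, ring C with C4 OMOM and C2 O–ring D | COCOc1cc2cc(c1)Oc1ccc(cc1)CCc1ccc(OCOC)cc1Oc1ccccc1CC2 | intermediate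
17 | dilithio macrocycle, lithium at ring A C4 and ring C C3 | COCOc1cc2cc(c1[Li])Oc1ccc(cc1)CCc1ccc(OCOC)c([Li])c1Oc1ccccc1CC2 | intermediate (not isolated)
18 | bis(dimethoxyboryl) macrocycle, B(OMe)2 at ring A C4 and ring C C3 | COCOc1cc2cc(c1B(OC)OC)Oc1ccc(cc1)CCc1ccc(OCOC)c(B(OC)OC)c1Oc1ccccc1CC2 | intermediate (not isolated)
19 | bis(methoxymethyl) ether of the target: ring A C3 OMOM and C4 OH, ring C C4 OMOM and C3 OH | COCOc1cc2cc(c1O)Oc1ccc(cc1)CCc1ccc(OCOC)c(O)c1Oc1ccccc1CC2 | intermediate
20 | target macrocycle CNP0114693.0, tetraphenol | Oc1cc2cc(c1O)Oc1ccc(cc1)CCc1ccc(O)c(O)c1Oc1ccccc1CC2 | target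

Total step count: 12. Longest linear sequence: 11 steps (steps 1–6 and 8–12, from compound 1); step 7 prepares the ring A aldehyde separately.

Steps most likely to fail

Step 11. The second metalation may stay incomplete, or the hindered, doubly ortho-oxygenated boronates may lose boron by protonolysis before the peroxide reaches them, which would return starting material or a mono-phenol. The fallback keeps the carbanions but replaces boron by carbon. It sets out from 16: the dilithio species 17, generated as in the main route, is quenched with DMF to give the macrocyclic dialdehyde F1. Baeyer–Villiger (Dakin-type) oxidation with mCPBA in CH2Cl2 buffered with NaHCO3 should move each electron-rich aryl group from carbon to oxygen and give the bis(formate) F2. Methanolysis with K2CO3 in MeOH then comes back to the route at 19.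

Step 10. Ring closure at the unactivated ring B bromide may be slow enough that intermolecular etherification or reductive loss of bromine takes over. The fallback reverses the roles of the partners and uses oxidative copper chemistry. It sets out from 15: Miyaura borylation (bis(pinacolato)diboron, Pd(dppf)Cl2, KOAc, dioxane, 80 °C) should give the pinacol boronate F3. Cleavage of the pinacol ester with NaIO4 and NH4OAc in aqueous acetone should give the boronic acid F4. Chan–Lam–Evans O-arylation (Cu(OAc)2, Et3N, 4 Å molecular sieves, CH2Cl2, air, high dilution) then closes the ring at room temperature and comes back to the route at 16.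

Step 2. Carbonyl addition may be sluggish because the ortho-phenoxide donates into the formyl group, so that the ylide decomposes before it is consumed. The fallback forms the diaryl ether first with a masked aldehyde, so that the Wittig step meets no phenoxide. It sets out from 2: SNAr with 2-fluorobenzonitrile (N#Cc1ccccc1F; K2CO3, DMF, 110 °C) should give the nitrile aldehyde F5. Wittig olefination with ylide 4 (from 3 and KOtBu in THF) should give the stilbene nitrile F6. Reduction with DIBAL-H in toluene at −78 °C, with hydrolysis of the aldimine on mild aqueous work-up, comes back to the route at 7.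

Further compounds
F1 | step 11 | macrocyclic dialdehyde, formyl groups at ring A C4 and ring C C3 | COCOc1cc2cc(c1C=O)Oc1ccc(cc1)CCc1ccc(OCOC)c(C=O)c1Oc1ccccc1CC2
F2 | step 11 | macrocyclic bis(formate), formyloxy groups at ring A C4 and ring C C3 | COCOc1cc2cc(c1OC=O)Oc1ccc(cc1)CCc1ccc(OCOC)c(OC=O)c1Oc1ccccc1CC2
F3 | step 10 | pinacol boronate of 15, boron in place of bromine on ring B | COCOc1ccc(CCc2ccc(cc2)B2OC(C)(C)C(C)(C)O2)c(Oc2ccccc2CCc2cc(O)cc(OCOC)c2)c1
F4 | step 10 | boronic acid of 15, B(OH)2 in place of bromine on ring B | COCOc1ccc(CCc2ccc(cc2)B(O)O)c(Oc2ccccc2CCc2cc(O)cc(OCOC)c2)c1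
F5 | step 2 | 2-[2-formyl-5-(methoxymethoxy)phenoxy]benzonitrile | COCOc1ccc(C=O)c(Oc2ccccc2C#N)c1
F6 | step 2 | 2-{2-[2-(4-bromophenyl)ethenyl]-5-(methoxymethoxy)phenoxy}benzonitrile, E/Z mixture | COCOc1ccc(C=Cc2ccc(Br)cc2)c(Oc2ccccc2C#N)c1
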